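The vessel is closed, stirred and held at one temperature. E and Z make L in it, and you have 3 runs from which to judge a dilute fourth flask, alder.

| flask | E | Z | time |
|---|---|---|---|
| birch | 0.500 M | 0.550 M |  |
| oak | 0.500 M | 0.830 M |  |
| elm | 1.50 M | 0.550 M |  |
| alder | 0.170 M | 0.180 M | 33 min |

| birch run: time / min | birch run: [L] / M | oak run: time / min | oak run: [L] / M | elm run: time / min | elm run: [L] / M |
|---|---|---|---|---|---|
| 1.3 | 0.012 | 1.3 | 0.025 | 1.3 | 0.028 |
| 2.1 | 0.011 | 2.1 | 0.021 | 2.1 | 0.044 |
| 3.3 | 0.020 | 3.3 | 0.039 | 3.3 | 0.067 |
| 5.2 | 0.031 | 5.2 | 0.061 | 5.2 | 0.097 |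
| 8.3 | 0.049 | 8.3 | 0.080 | 8.3 | 0.131 |
| 13 | 0.070 | 13 | 0.109 | 13 | 0.166 |
| 21 | 0.092 | 21 | 0.136 | 21 | 0.200 |
| 33 | 0.104 | 33 | 0.152 | 33 | 0.203 |

(readings scatter by 0.004 M)

* the exponent of [Z] in the starting rate at the charge of the birch run (at the point where two percent of the E have become L)
* the exponent of [E] in the starting rate at the charge of the birch run (at the point where two percent of the E have become L) (one fixed amount of L, the same in the runs compared)
* L in the alder run at 33 min, as a share of the E charged

- Overall: E + Z -> L.
- Constant volume, constant temperature.
- The analysis sees a species whether free or bound.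
- An order is taken over about fifteen percent of the charge, up and down.

1. Take the early slope s, the reading at 5.2 min over that time. For birch, s is 0.00596 M min⁻¹.

2. Compare readings at that same time. Oak against birch gives the exponent of Z, n_Z = 1.64. Elm against birch gives the exponent of E, n_E = 1.04.

3. Define the ceiling Y, the share of charged E turned by a given time if the early slope, scaled to the charge, stayed straight. For alder at 33 min, Y is 6.01%. With exponent 1 in Z, the lowest I allow, the same reckoning gives a looser upper mark of 12.4%.

4. Now the floor. Birch bends: its reading at 33 min is 0.529 of its straight line. Suppose alder bends as birch does, apply that share to Y, and you get 3.18%. With exponent 2 in Z, the highest I allow, the same supposition gives a looser lower mark of 2.14%.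

5. My bracket for alder, an estimate from single readings, therefore runs from 3.18% to 6.01%. The forecast gives 1.6 for Z, 1.05 for E and 5% for alder. That last value lies inside my bracket, above the floor and below the ceiling. The forecast says the stalls suggest “a reversible approach to equilibrium”.

The flask gives 1.4 for Z, 1.1 for E and 5.86% for alder, which is 0.975 of its Y and below it.

    E + 2 Z → L + Z (0.1782 M⁻² min⁻¹)
    L → Oz (0.02616 min⁻¹)
    2 Z ⇌ Z2, settled at all times (1.460 M⁻¹)

In birch, the exponent of Z stands at 1.4 because of the tying up of 2 Z as Z2. The same run without that tying gives 2.1, above the forecast's 1.6. Elm's Y at 33 min, from its own early slope, is 41.0% of its E, and its last reading stands at 13.5%.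

All runs come from a simulation with made-up constants; the scatter is artificial.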